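**Abbreviations:** TBS = tert-butyldimethylsilyl, TES = triethylsilyl.

**Locants:** ring A is the oxane (O1, C2–C6). C2 bears aryl ring 2, C4 the axial OH, C6 the CH2CH2–aryl ring 3 arm. The chain on C3 runs aryl ring 1–C1′H=C2′H–C3′H(C3)–C4′H2–C5′H(OH)–C6′H2–C7′H2–aryl ring 4.
**Cuts, in retrosynthetic order:** C5′ carbinol to ketone; C3′–C4′ (allyl cation plus the enol silane of raspberry ketone); C2′–C3′ (alkenyl iodide plus ring A aldehyde); ring A at O1–C2 and C2–C3 (aldehyde plus δ-hydroxy-β-keto ester); C3–C4 and C5–C6 (two acetate Claisen units).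
**Forward:** the C6–C3′ chain grows by Claisen, hydrogenation, Claisen. Ring A, the only ring made, closes by Knoevenagel/oxa-Michael. C4 is reduced, the ester carbon (C3′) becomes the styryl carbinol acetate, the C4′–C7′ fragment is joined, and desilylation and enzymatic reduction finish the route.
**Enabling feature:** the para oxygen of aryl ring 1 is conjugated through its six ring carbons and C1′=C2′ with C3′. A leaving group on C3′ (either epimer) therefore ionises to one planar, vinylogous para-quinone-methide-type cation that sits directly on stereodefined C3 of ring A.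
**Stereochemistry:** C6 from Noyori hydrogenation; C2 and C3 by equilibration against C6; C4 by equatorial hydride attack; C3′ by ring A control in the stereoconvergent key step; C5′ by a ketoreductase; the E alkene from Takai olefination.

Key step: step 14

Assumption: a Prelog-selective ketoreductase that accepts ketone 22 is taken to be found by screening a commercial enzyme panel.

Step 1
Reactants: 1 methyl 3-(4-hydroxyphenyl)propanoate
Product: 2 methyl 3-[4-(TBSO)phenyl]propanoate
Conditions: TBSCl, imidazole, DMF, rt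
Reagents that add atoms: tert-butyldimethylsilyl chloride, CC(C)(C)[Si](C)(C)Cl
Why: Imidazole-promoted silyl ether protection of the phenol, chosen because aryl TBS ethers should survive the enolate, hydride, chromium and Lewis acid steps and all fall to fluoride in step 15.

Step 2
Reactants: 2 methyl 3-[4-(TBSO)phenyl]propanoate
Product: 3 methyl 3-oxo-5-[4-(TBSO)phenyl]pentanoate
Conditions: MeOAc and LiN(i-Pr)2 (3 equiv each), THF, −78 °C; then 2, −78 to −20 °C; aq NH4Cl
Reagents that add atoms: methyl acetate, COC(C)=O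
Why: Crossed Claisen condensation in which the fully preformed lithium enolate of methyl acetate is acylated by ester 2 and the excess base stores the product as its enolate, which drives the equilibrium.

Step 3
Reactants: 3 methyl 3-oxo-5-[4-(TBSO)phenyl]pentanoate
Product: 4 methyl (3S)-3-hydroxy-5-[4-(TBSO)phenyl]pentanoate
Conditions: RuCl2[(S)-BINAP] (0.5 mol %), H2 (10 bar), MeOH, 50 °C
Reagents that add atoms: none
Why: Noyori asymmetric hydrogenation of a β-keto ester, in which ester chelation to the (S)-BINAP ruthenium catalyst fixes the carbonyl face and should set the future C6 as S, by analogy with methyl acetoacetate where (R)-BINAP gives the (R) alcohol.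

Step 4
Reactants: 4 methyl (3S)-3-hydroxy-5-[4-(TBSO)phenyl]pentanoate
Product: 5 methyl (5S)-5-hydroxy-3-oxo-7-[4-(TBSO)phenyl]heptanoate
Conditions: MeOAc and LiN(i-Pr)2 (4.5 equiv each), THF, −78 °C; then 4, −78 to −10 °C; AcOH then aq NH4Cl, cold
Reagents that add atoms: methyl acetate, COC(C)=O
Why: Second crossed Claisen condensation (the standard two-carbon extension of β-hydroxy esters to δ-hydroxy-β-keto esters), run with extra base so that the hydroxyl travels as its alkoxide and the stereocentre is untouched.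

Step 5
Reactants: 5 methyl (5S)-5-hydroxy-3-oxo-7-[4-(TBSO)phenyl]heptanoate; 6 4-(TBSO)benzaldehyde
Product: 8 methyl (2S,3R,6S)-4-oxo-2-[4-(TBSO)phenyl]-6-{2-[4-(TBSO)phenyl]ethyl}oxane-3-carboxylate, via Knoevenagel enone 7 (not isolated)
Conditions: BF3·OEt2 (0.3 equiv), 4 Å molecular sieves, CH2Cl2, 0 °C to rt
Reagents that add atoms: none
Why: Maitland–Japp type sequence (Knoevenagel condensation, then 6-endo-trig oxa-Michael closure of ring A), in which reversible oxa-Michael addition and enolisation at C3 should let C2 and C3 settle against C6 in the all-equatorial 2,6-cis-2,3-trans keto form.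

Step 6
Reactants: 8 the ring A keto ester
Product: 9 methyl (2S,3S,4S,6S)-4-hydroxy-2-[4-(TBSO)phenyl]-6-{2-[4-(TBSO)phenyl]ethyl}oxane-3-carboxylate (OH axial)
Conditions: Li[HB(s-Bu)3] (1.2 equiv), THF, −78 °C; aq NH4Cl
Reagents that add atoms: none
Why: Substrate-controlled ketone reduction with a bulky trialkylborohydride, whose axial approach is blocked by the axial hydrogens on C2 and C6 so that hydride should enter equatorially and give the axial (4S) alcohol cis to the C3 ester.

Step 7
Reactants: 9 the axial hydroxy ester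
Product: 10 methyl (2S,3R,4S,6S)-4-(TESO)-2-[4-(TBSO)phenyl]-6-{2-[4-(TBSO)phenyl]ethyl}oxane-3-carboxylate
Conditions: Et3SiOTf, 2,6-lutidine, CH2Cl2, −78 to 0 °C
Reagents that add atoms: triethylsilyl triflate, CC[Si](CC)(CC)OS(=O)(=O)C(F)(F)F
Why: Silyl triflate silylation of a hindered axial alcohol, with the small TES group chosen to protect the coming aldehyde from retro-aldol loss while leaving the C4 flank of C3′ open for step 14.

Step 8
Reactants: 10 the TES-protected ester
Product: 11 (2S,3R,4S,6S)-4-(TESO)-2-[4-(TBSO)phenyl]-6-{2-[4-(TBSO)phenyl]ethyl}oxane-3-carbaldehyde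
Conditions: i-Bu2AlH (1.15 equiv), toluene, −78 °C; MeOH, then aq potassium sodium tartrate
Reagents that add atoms: none
Why: Low-temperature partial reduction of a methyl ester to the aldehyde with i-Bu2AlH, standard for β-silyloxy esters, run and worked up cold and neutral so that C3 does not epimerise and the β-silyloxy group is not eliminated.

Step 9
Reactants: 6 4-(TBSO)benzaldehyde
Product: 12 (E)-1-(2-iodoethenyl)-4-(TBSO)benzene
Conditions: CHI3 (2 equiv), CrCl2 (6 equiv), THF, 0 °C
Reagents that add atoms: iodoform, IC(I)I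
Why: Takai olefination, which converts aromatic aldehydes into (E)-alkenyl iodides and thereby fixes the E geometry of C1′=C2′.

Step 10
Reactants: 11 the ring A aldehyde; 12 (E)-1-(2-iodoethenyl)-4-(TBSO)benzene
Product: 14 (E)-1-[ring A of 11 bonded through C3]-3-[4-(TBSO)phenyl]prop-2-en-1-ol as both C3′ epimers, via alkenylchromium dichloride 13 (not isolated)
Conditions: CrCl2 (4 equiv), NiCl2 (2 mol %), DMF/THF, rt
Reagents that add atoms: none
Why: Nozaki–Hiyama–Kishi coupling, whose non-basic organochromium nucleophile adds to hindered, base-sensitive aldehydes with retention of alkene geometry, and whose new carbinol centre at C3′ need not be controlled because step 14 erases it.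

Step 11
Reactants: 14 the allylic alcohol (both C3′ epimers)
Product: 15 the corresponding C3′ acetate (both C3′ epimers)
Conditions: Ac2O, Et3N, DMAP (cat.), CH2Cl2, 0 °C to rt; filtration through Et3N-washed silica
Reagents that add atoms: acetic anhydride, CC(=O)OC(C)=O
Why: DMAP-catalysed acetylation turns the C3′ hydroxyl into a leaving group that ionises under catalytic Me3SiOTf, and allylic transposition on handling would be harmless because both regioisomers lead to the same cation.

Step 12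
Reactants: 16 4-(4-hydroxyphenyl)butan-2-one (raspberry ketone)
Product: 17 4-[4-(TBSO)phenyl]butan-2-one
Conditions: TBSCl, imidazole, DMF, rt
Reagents that add atoms: tert-butyldimethylsilyl chloride, CC(C)(C)[Si](C)(C)Cl
Why: Silyl ether protection of the phenol, needed so that the acidic OH does not quench the enolate of step 13 or the cation of step 14.

Step 13
Reactants: 17 4-[4-(TBSO)phenyl]butan-2-one
Product: 19 2-(trimethylsilyloxy)-4-[4-(TBSO)phenyl]but-1-ene, via lithium enolate 18 (not isolated)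
Conditions: LiN(i-Pr)2 (1.05 equiv), THF, −78 °C; Me3SiCl; pentane, cold aq NaHCO3
Reagents that add atoms: trimethylsilyl chloride, C[Si](C)(C)Cl
Why: Kinetic silyl enol ether formation, in which deprotonation of the methyl ketone at the less hindered CH3 group and O-silylation should give the terminal enol silane needed for bonding through C4′.

Step 14
Reactants: 15 the C3′ acetate (both epimers); 19 2-(trimethylsilyloxy)-4-[4-(TBSO)phenyl]but-1-ene
Product: 21 (3′S)-ketone with the full skeleton (C5′=O; four aryl OTBS; 4-OTES; ring A 2S,3R,4S,6S), via allyl cation 20 (not isolated)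
Conditions: 19 (2.5 equiv), Me3SiOTf (0.15 equiv), 2,6-di-tert-butyl-4-methylpyridine (0.3 equiv), CH2Cl2, −78 °C
Reagents that add atoms: none
Why: Me3SiOTf ionises both C3′ epimers of 15 (and any allyl-transposed isomer) to the same planar, E-configured allyl cation 20, whose charge runs from C3′ over C2′=C1′ and the six carbons of aryl ring 1 to the para silyloxy oxygen (an O-silylated vinylogous para-quinone methide), so the epimer mixture is funnelled stereoconvergently; the CH2 terminus of enol silane 19 then bonds to C3′ and Me3Si+ passes to acetate, which returns the catalyst. The closest known reaction type is the Lewis acid mediated SN1 alkylation of silyl enol ethers with 1-arylallyl and benzylic acetates (Mukaiyama-type cation capture). No ring is closed. The one new stereocentre, C3′, is controlled by ring A: allylic 1,3-strain keeps the axial C3–H in the plane of the cation, the equatorial aryl ring 2 on C2 then screens one face, and the nucleophile enters past C4, whose equatorial site holds only H because the silyloxy group is axial, which should give 3′S. The step needs regioselectivity for C3′ over benzylic C1′, which attack with retention of the styrene conjugation should secure, and chemoselectivity over opening of the C2–O1 benzylic ether and over proton loss from C3, which the better acetate leaving group, −78 °C, the hindered pyridine base and the high nucleophilicity of 19 should secure. The E alkene is kept because the cation is born from the E acetate in its extended shape.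

Step 15
Reactants: 21 the silyl-protected ketone
Product: 22 (3′S)-ketone tetraphenol (C5′=O; free axial 4-OH; ring A 2S,3S,4S,6S)
Conditions: n-Bu4NF (6 equiv), AcOH (6 equiv), THF, 0 °C to rt
Reagents that add atoms: none
Why: Fluoride-mediated global desilylation, buffered with acetic acid so that the phenoxides are protonated as they form and neither the ketone nor C3′ meets strong base.

Step 16
Reactants: 22 the ketone tetraphenol
Product: 23 blepharocalyxin C
Conditions: Prelog-selective NADPH-dependent ketoreductase (short-chain dehydrogenase/reductase class), NADP+ (cat.), 2-propanol (10 % v/v), DMSO (10 % v/v), phosphate buffer pH 7.0, 30 °C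
Reagents that add atoms: none
Why: Enzymatic asymmetric ketone reduction, in which the binding pockets tell the branched C4′ side from the linear 2-arylethyl side (a distinction no small hydride reagent makes) and hydride transfer from NADPH to the Re face should set 5′S while alkene, phenols and the other stereocentres are untouched.

**Compound list**

1 | methyl 3-(4-hydroxyphenyl)propanoate | COC(=O)CCc1ccc(O)cc1 | starting material
2 | methyl 3-[4-(TBSO)phenyl]propanoate | COC(=O)CCc1ccc(O[Si](C)(C)C(C)(C)C)cc1 | intermediate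
3 | methyl 3-oxo-5-[4-(TBSO)phenyl]pentanoate | COC(=O)CC(=O)CCc1ccc(O[Si](C)(C)C(C)(C)C)cc1 | intermediate
4 | methyl (3S)-3-hydroxy-5-[4-(TBSO)phenyl]pentanoate | COC(=O)C[C@@H](O)CCc1ccc(O[Si](C)(C)C(C)(C)C)cc1 | intermediate
5 | methyl (5S)-5-hydroxy-3-oxo-7-[4-(TBSO)phenyl]heptanoate | COC(=O)CC(=O)C[C@@H](O)CCc1ccc(O[Si](C)(C)C(C)(C)C)cc1 | intermediate
6 | 4-(TBSO)benzaldehyde | O=Cc1ccc(O[Si](C)(C)C(C)(C)C)cc1 | starting material
7 | methyl (5S)-5-hydroxy-3-oxo-2-[4-(TBSO)benzylidene]-7-[4-(TBSO)phenyl]heptanoate (alkene isomers; not isolated) | COC(=O)C(=Cc1ccc(O[Si](C)(C)C(C)(C)C)cc1)C(=O)C[C@@H](O)CCc1ccc(O[Si](C)(C)C(C)(C)C)cc1 | intermediate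
8 | methyl (2S,3R,6S)-4-oxo-2-[4-(TBSO)phenyl]-6-{2-[4-(TBSO)phenyl]ethyl}oxane-3-carboxylate (all substituents equatorial) | COC(=O)[C@@H]1[C@@H](c2ccc(O[Si](C)(C)C(C)(C)C)cc2)O[C@@H](CCc2ccc(O[Si](C)(C)C(C)(C)C)cc2)CC1=O | intermediate
9 | methyl (2S,3S,4S,6S)-4-hydroxy-2-[4-(TBSO)phenyl]-6-{2-[4-(TBSO)phenyl]ethyl}oxane-3-carboxylate (axial OH) | COC(=O)[C@@H]1[C@@H](c2ccc(O[Si](C)(C)C(C)(C)C)cc2)O[C@@H](CCc2ccc(O[Si](C)(C)C(C)(C)C)cc2)C[C@@H]1O | intermediate
10 | methyl (2S,3R,4S,6S)-4-(TESO)-2-[4-(TBSO)phenyl]-6-{2-[4-(TBSO)phenyl]ethyl}oxane-3-carboxylate | COC(=O)[C@@H]1[C@@H](c2ccc(O[Si](C)(C)C(C)(C)C)cc2)O[C@@H](CCc2ccc(O[Si](C)(C)C(C)(C)C)cc2)C[C@@H]1O[Si](CC)(CC)CC | intermediate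
11 | (2S,3R,4S,6S)-4-(TESO)-2-[4-(TBSO)phenyl]-6-{2-[4-(TBSO)phenyl]ethyl}oxane-3-carbaldehyde | O=C[C@@H]1[C@@H](c2ccc(O[Si](C)(C)C(C)(C)C)cc2)O[C@@H](CCc2ccc(O[Si](C)(C)C(C)(C)C)cc2)C[C@@H]1O[Si](CC)(CC)CC | intermediate
12 | (E)-1-(2-iodoethenyl)-4-(TBSO)benzene | I/C=C/c1ccc(O[Si](C)(C)C(C)(C)C)cc1 | intermediate
13 | (E)-2-[4-(TBSO)phenyl]ethenylchromium dichloride (not isolated) | Cl[Cr](Cl)/C=C/c1ccc(O[Si](C)(C)C(C)(C)C)cc1 | intermediate
14 | allylic alcohol, OH on C3′, both C3′ epimers, ring A as in 11, E alkene | CC(C)(C)[Si](C)(C)Oc1ccc(/C=C/C(O)[C@@H]2[C@@H](c3ccc(O[Si](C)(C)C(C)(C)C)cc3)O[C@@H](CCc3ccc(O[Si](C)(C)C(C)(C)C)cc3)C[C@@H]2O[Si](CC)(CC)CC)cc1 | intermediate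
15 | allylic acetate, OAc on C3′, both C3′ epimers, ring A as in 11, E alkene | CC(C)(C)[Si](C)(C)Oc1ccc(/C=C/C(OC(C)=O)[C@@H]2[C@@H](c3ccc(O[Si](C)(C)C(C)(C)C)cc3)O[C@@H](CCc3ccc(O[Si](C)(C)C(C)(C)C)cc3)C[C@@H]2O[Si](CC)(CC)CC)cc1 | intermediate
16 | 4-(4-hydroxyphenyl)butan-2-one (raspberry ketone) | CC(=O)CCc1ccc(O)cc1 | starting material
17 | 4-[4-(TBSO)phenyl]butan-2-one | CC(=O)CCc1ccc(O[Si](C)(C)C(C)(C)C)cc1 | intermediate
18 | lithium 4-[4-(TBSO)phenyl]but-1-en-2-olate (not isolated) | [Li+].[O-]C(=C)CCc1ccc(O[Si](C)(C)C(C)(C)C)cc1 | intermediate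
19 | 2-(trimethylsilyloxy)-4-[4-(TBSO)phenyl]but-1-ene | C=C(O[Si](C)(C)C)CCc1ccc(O[Si](C)(C)C(C)(C)C)cc1 | intermediate
20 | E-configured C1′–C3′ allyl cation on C3 of ring A, as its triflate ion pair (not isolated) | CC(C)(C)[Si](C)(C)Oc1ccc(/C=C/[CH+][C@@H]2[C@@H](c3ccc(O[Si](C)(C)C(C)(C)C)cc3)O[C@@H](CCc3ccc(O[Si](C)(C)C(C)(C)C)cc3)C[C@@H]2O[Si](CC)(CC)CC)cc1.[O-]S(=O)(=O)C(F)(F)F | intermediate
21 | (3′S)-ketone, C5′=O, four aryl OTBS, 4-OTES, ring A 2S,3R,4S,6S, E alkene | CC(C)(C)[Si](C)(C)Oc1ccc(/C=C/[C@H](CC(=O)CCc2ccc(O[Si](C)(C)C(C)(C)C)cc2)[C@@H]2[C@@H](c3ccc(O[Si](C)(C)C(C)(C)C)cc3)O[C@@H](CCc3ccc(O[Si](C)(C)C(C)(C)C)cc3)C[C@@H]2O[Si](CC)(CC)CC)cc1 | intermediate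
22 | (5S,6E)-5-[(2S,3S,4S,6S)-4-hydroxy-2-(4-hydroxyphenyl)-6-[2-(4-hydroxyphenyl)ethyl]oxan-3-yl]-1,7-bis(4-hydroxyphenyl)hept-6-en-3-one | Oc1ccc(/C=C/[C@H](CC(=O)CCc2ccc(O)cc2)[C@@H]2[C@@H](c3ccc(O)cc3)O[C@@H](CCc3ccc(O)cc3)C[C@@H]2O)cc1 | intermediate
23 | blepharocalyxin C, (2S,3S,4S,6S)-3-[(1E,3S,5S)-5-hydroxy-1,7-bis(4-hydroxyphenyl)hept-1-en-3-yl]-2-(4-hydroxyphenyl)-6-[2-(4-hydroxyphenyl)ethyl]oxan-4-ol | Oc1ccc(/C=C/[C@H](C[C@@H](O)CCc2ccc(O)cc2)[C@@H]2[C@@H](c3ccc(O)cc3)O[C@@H](CCc3ccc(O)cc3)C[C@@H]2O)cc1 | target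

Total step count: 16. Longest linear sequence: 13 steps (steps 1–8, 10, 11, 14, 15, 16).

**Steps most likely to fail**

**Step 14.** The cation may be captured at benzylic C1′, the nucleophile may attack the wrong face, or a proton may be lost from C3 to give a diene. In the fallback the bond is made sigmatropically, so that site and configuration are fixed by a cyclic transition state.
- The fallback sets out from aldehyde 11. Takai olefination (CHI3, CrCl2, THF) gives the ring A (E)-alkenyl iodide F1.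
- A catalytic asymmetric Nozaki–Hiyama–Kishi addition of F1 to aldehyde 6 (CrCl2, NiCl2, chiral oxazoline–sulfonamide ligand) gives the (1′R)-1-aryl allylic alcohol F2.
- DMAP-catalysed transesterification of F2 with β-keto ester 3 (toluene, heat, removal of MeOH) gives the allyl β-keto ester F3.
- Dianion Carroll rearrangement (LiN(i-Pr)2, 2 equiv, THF, −78 °C to rt) should pass through a chair with aryl ring 1 equatorial. It should carry the C1′ configuration suprafacially to C3′ and form the E alkene, giving the β-keto acid F4.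
- F4 loses CO2 on gentle warming and rejoins the route at ketone 21.

**Step 16.** There may be no turnover because the bulky ketone is not accepted, or the enzyme may discriminate poorly between the two faces.
- The fallback sets out from the silyl-protected ketone 21. NaBH4 (MeOH/THF, 0 °C) gives both C5′ carbinols, the (5′S) alcohol F5 and the (5′R) alcohol F6.
- F5 and F6 are diastereomers and are separated by chromatography.
- F6 is returned to 21 with Dess–Martin periodinane and recycled.
- F5 is desilylated under the conditions of step 15 and rejoins the route at 23.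

**Step 6.** The hydride reagent may enolise the β-keto ester in place of reducing it, or the preference for equatorial attack may erode.
- The fallback sets out from keto ester 8. NaBH4 (MeOH, −40 °C, axial attack) gives the equatorial (4R) alcohol F7.
- Mitsunobu inversion with chloroacetic acid (PPh3, diisopropyl azodicarboxylate, toluene) gives the axial (4S) chloroacetate F8.
- Thiourea and NaHCO3 in EtOH remove the chloroacetyl group without touching the aryl silyl ethers or the methyl ester, and the route is rejoined at 9.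

**Further compounds**

F1 | step 14 | (2S,3R,4S,6S)-3-[(E)-2-iodoethenyl]-4-(TESO)-2-[4-(TBSO)phenyl]-6-{2-[4-(TBSO)phenyl]ethyl}oxane | I/C=C/[C@@H]1[C@@H](c2ccc(O[Si](C)(C)C(C)(C)C)cc2)O[C@@H](CCc2ccc(O[Si](C)(C)C(C)(C)C)cc2)C[C@@H]1O[Si](CC)(CC)CC
F2 | step 14 | (1′R,2′E)-allylic alcohol with OH on benzylic C1′ and ring A of 11 on C3′ | CC(C)(C)[Si](C)(C)Oc1ccc([C@H](O)/C=C/[C@@H]2[C@@H](c3ccc(O[Si](C)(C)C(C)(C)C)cc3)O[C@@H](CCc3ccc(O[Si](C)(C)C(C)(C)C)cc3)C[C@@H]2O[Si](CC)(CC)CC)cc1
F3 | step 14 | 3-oxo-5-[4-(TBSO)phenyl]pentanoate ester of F2 (1′R) | CC(C)(C)[Si](C)(C)Oc1ccc([C@H](OC(=O)CC(=O)CCc2ccc(O[Si](C)(C)C(C)(C)C)cc2)/C=C/[C@@H]2[C@@H](c3ccc(O[Si](C)(C)C(C)(C)C)cc3)O[C@@H](CCc3ccc(O[Si](C)(C)C(C)(C)C)cc3)C[C@@H]2O[Si](CC)(CC)CC)cc1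
F4 | step 14 | β-keto acid, 21 with CO2H on C4′ (both C4′ epimers) | CC(C)(C)[Si](C)(C)Oc1ccc(/C=C/[C@H](C(C(=O)O)C(=O)CCc2ccc(O[Si](C)(C)C(C)(C)C)cc2)[C@@H]2[C@@H](c3ccc(O[Si](C)(C)C(C)(C)C)cc3)O[C@@H](CCc3ccc(O[Si](C)(C)C(C)(C)C)cc3)C[C@@H]2O[Si](CC)(CC)CC)cc1
F5 | step 16 | (3′S,5′S)-alcohol, 23 with four aryl OTBS and 4-OTES | CC(C)(C)[Si](C)(C)Oc1ccc(/C=C/[C@H](C[C@@H](O)CCc2ccc(O[Si](C)(C)C(C)(C)C)cc2)[C@@H]2[C@@H](c3ccc(O[Si](C)(C)C(C)(C)C)cc3)O[C@@H](CCc3ccc(O[Si](C)(C)C(C)(C)C)cc3)C[C@@H]2O[Si](CC)(CC)CC)cc1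
F6 | step 16 | (3′S,5′R)-alcohol, C5′ epimer of F5 | CC(C)(C)[Si](C)(C)Oc1ccc(/C=C/[C@H](C[C@H](O)CCc2ccc(O[Si](C)(C)C(C)(C)C)cc2)[C@@H]2[C@@H](c3ccc(O[Si](C)(C)C(C)(C)C)cc3)O[C@@H](CCc3ccc(O[Si](C)(C)C(C)(C)C)cc3)C[C@@H]2O[Si](CC)(CC)CC)cc1
F7 | step 6 | methyl (2S,3S,4R,6S)-4-hydroxy-2-[4-(TBSO)phenyl]-6-{2-[4-(TBSO)phenyl]ethyl}oxane-3-carboxylate (equatorial OH) | COC(=O)[C@@H]1[C@@H](c2ccc(O[Si](C)(C)C(C)(C)C)cc2)O[C@@H](CCc2ccc(O[Si](C)(C)C(C)(C)C)cc2)C[C@H]1O
F8 | step 6 | methyl (2S,3S,4S,6S)-4-(chloroacetoxy)-2-[4-(TBSO)phenyl]-6-{2-[4-(TBSO)phenyl]ethyl}oxane-3-carboxylate (axial ester) | COC(=O)[C@@H]1[C@@H](c2ccc(O[Si](C)(C)C(C)(C)C)cc2)O[C@@H](CCc2ccc(O[Si](C)(C)C(C)(C)C)cc2)C[C@@H]1OC(=O)CCl
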